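**Plan**
Retrosynthesis: the C3' and C6' quinone carbonyls of ring B go back to two aryl methyl ethers. Ring A is then cut at C4a–C5, C5–C6 and C7–C8 (C8–C8a comes from a 1,2-shift), and the C2–C1' bond is cut last.
Enabling feature: ring A is a resorcinol monomethyl ether (C5–OH and C7–OMe, meta) fused through C4a=C8a to the 4-pyranone ring C. O1, C2, C3–O and C4=O of ring C are those of a 5-hydroxy-4-pyranone-2-carboxylic acid, so the carboxyl carbon on C8a can become C5.
Forward: ring C is bought, ring B is joined at C2 by cross-coupling, the carboxyl group becomes a diazoketone, and ring A is closed onto the pyranone by a ketene–ynol ether benzannulation.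
The ketene oxygen ends as the only free phenol (C5–OH) and the ynol ether oxygen as C7–OMe, so ring A needs no protecting group.
Halogenation and the carboxyl oxidation level are in place before the electron-rich ring B arrives, and ring B is oxidised to the quinone only in the last step.
Stereochemistry: the target has no stereocentre, and the transient centres of the cascade are erased on aromatisation.

Key step: step 8

Remark: flavone numbering (ring C: O1, C2, C3, C4; ring A: C4a, C5–C8, C8a; ring B: C1'–C6') is also used for the intermediates, and rotation about C2–C1' is taken as free because the target is drawn without an axial descriptor.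

**Step 1**
Reactants: 1 1,2,3,5-tetramethoxybenzene
Product: 4 (2,3,4,6-tetramethoxyphenyl)boronic acid, via aryllithium 2 (not isolated), via lithium arylborate 3 (not isolated)
Conditions: n-BuLi, THF, 0 °C to rt; B(OMe)3, −78 °C to rt; 1 M HCl, 0 °C
Reagents that add atoms: trimethyl borate COB(OC)OC; water O
Why: Directed ortho-lithiation followed by borylation, in which the two ring hydrogens of 1 are equivalent and each lies between two methoxy groups, so a single aryllithium forms and is trapped by the borate ester before cold hydrolysis.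

**Step 2**
Reactants: 5 comenic acid (5-hydroxy-4-oxo-4H-pyran-2-carboxylic acid)
Product: 6 6-bromo-5-hydroxy-4-oxo-4H-pyran-2-carboxylic acid
Conditions: Br2 (1.0 equiv), H2O, rt
Reagents that add atoms: bromine BrBr
Why: Electrophilic bromination of a 5-hydroxy-4-pyranone goes to C6, the β-carbon of the C5 enol and the only ring position activated by the hydroxyl group, which is long-established behaviour for this class.

**Step 3**
Reactants: 6 6-bromo-5-hydroxy-4-oxo-4H-pyran-2-carboxylic acid
Product: 7 methyl 6-bromo-5-methoxy-4-oxo-4H-pyran-2-carboxylate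
Conditions: MeI (3 equiv), K2CO3, DMF, rt
Reagents that add atoms: iodomethane CI
Why: Double SN2 O-alkylation (Williamson type), in which carbonate deprotonates both the carboxylic acid and the acidic enol, so one operation installs the future C3 methoxy group and a coupling-stable ester.

**Step 4**
Reactants: 7 methyl 6-bromo-5-methoxy-4-oxo-4H-pyran-2-carboxylate; 4 (2,3,4,6-tetramethoxyphenyl)boronic acid (1.5 equiv)
Product: 8 methyl 5-methoxy-4-oxo-6-(2,3,4,6-tetramethoxyphenyl)-4H-pyran-2-carboxylate
Conditions: Pd(OAc)2 (5 mol %), SPhos (10 mol %), K3PO4 (anhydrous), toluene, 90 °C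
Reagents that add atoms: none
Why: Suzuki–Miyaura coupling, in which the C–Br bond is a vinylogous acyl bromide that adds readily to zerovalent palladium, the bulky electron-rich SPhos ligand is the established answer to di-ortho-substituted boronic acids, and the water-poor medium spares the ester and the bromide from hydroxide.

**Step 5**
Reactants: 8 methyl 5-methoxy-4-oxo-6-(2,3,4,6-tetramethoxyphenyl)-4H-pyran-2-carboxylate
Product: 10 5-methoxy-4-oxo-6-(2,3,4,6-tetramethoxyphenyl)-4H-pyran-2-carboxylic acid, via lithium carboxylate 9 (not isolated)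
Conditions: LiOH (1.1 equiv), THF/H2O, 0 °C; 1 M HCl
Reagents that add atoms: lithium hydroxide [Li+].[OH-]
Why: Saponification (BAc2), in which the ester on the electron-poor pyranone is strongly activated and is cleaved by one equivalent of hydroxide at 0 °C faster than hydroxide adds to the ring.

**Step 6**
Reactants: 10 5-methoxy-4-oxo-6-(2,3,4,6-tetramethoxyphenyl)-4H-pyran-2-carboxylic acid
Product: 12 2-diazo-1-[5-methoxy-4-oxo-6-(2,3,4,6-tetramethoxyphenyl)-4H-pyran-2-yl]ethanone, via mixed anhydride 11 (not isolated)
Conditions: i-BuOCOCl, N-methylmorpholine, THF, −15 °C; CH2N2, Et2O, −15 to 0 °C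
Reagents that add atoms: diazomethane C=[N+]=[N-]
Why: Arndt–Eistert-type acylation of diazomethane, in which the mixed carbonic anhydride is attacked at the more electrophilic pyranoyl carbonyl, the carbonate leaving group takes up the proton, and the cold, acid-free conditions disfavour chloromethyl ketone formation, dipolar cycloaddition to the pyranone C=C bond and electrophilic attack on ring B.

**Step 7**
Reactants: 13 chloroacetaldehyde dimethyl acetal (2-chloro-1,1-dimethoxyethane)
Product: 15 methoxyethyne, via sodium methoxyethynide 14 (not isolated)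
Conditions: NaNH2 (3.1 equiv), liq. NH3, −33 °C; sat. aq. NaCl, −70 °C to rt, distilled into a −78 °C trap
Reagents that add atoms: none
Why: Double base-induced elimination (loss of methanol, then of HCl) of a chloroacetal with sodium amide is the standard preparation of 1-alkoxyalkynes, and the third equivalent of base holds the volatile product as its acetylide until the cold quench.

**Step 8**
Reactants: 12 2-diazo-1-[5-methoxy-4-oxo-6-(2,3,4,6-tetramethoxyphenyl)-4H-pyran-2-yl]ethanone; 15 methoxyethyne (4 equiv)
Product: 20 5-hydroxy-3,7-dimethoxy-2-(2,3,4,6-tetramethoxyphenyl)-4H-chromen-4-one, via pyranonylketene 16 (not isolated), via cyclobutenone 17 (not isolated), via dienylketene 18 (not isolated), via cyclohexadienone 19 (not isolated)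
Conditions: ClCH2CH2Cl (0.03 M, degassed), hν (420 nm LEDs), sealed Pyrex vessel, 0 °C; Ar purge; 85 °C
Reagents that add atoms: none
Why: Proposed new method: excitation of the diazoketone expels N2 and shifts the pyranonyl group from the acyl carbon to the diazo carbon (Wolff rearrangement, making C8–C8a), and ketene 16 is captured by 15 in a [2+2] cycloaddition in which the nucleophilic CH terminus of the ynol ether bonds to the ketene carbonyl carbon (C6–C5) and the methoxy-bearing carbon to the α-carbon (C7–C8), which fixes the meta relation of C5–O and C7–OMe in cyclobutenone 17. On heating, 17 opens by a reversible conrotatory four-electron process (the old C5–C8 bond breaks) to dienylketene 18; only the isomer with the pyranonyl group cis to the ketene arm can react on, and the other one drains back through 17. Ring A, the only ring formed, closes by a disrotatory six-electron electrocyclisation (six-membered, C4a–C5) that uses C8a=C4a of the pyranone as the third π bond; C4a is the only carbon neighbour of C8a, so there is no regiochemical choice, and as the β-carbon of the O1–C8a=C4a enol ether it is polarity-matched to the ketene carbon. Dienone 19 holds its C4a hydrogen between two carbonyl groups and enolises at once to the chelated C5 phenol, so the racemic centres of 17 and 19 vanish, no stereocentre has to be controlled, and the single phenol is set apart from the six methyl ethers without a protecting group. The closest known reaction type is the Danheiser benzannulation in its diazoketone form, established for vinyl, aryl and five-membered heteroaryl diazoketones with alkoxy- and siloxyalkynes, whereas a 4-pyranone has not yet served as the alkene partner; its weak aromatic stabilisation should make the electrocyclisation easier than with a benzene ring. The needed chemoselectivity is that only the diazoketone is excited, which 420 nm light secures because it reaches the n–π* band of the diazoketone and not the 4-pyranone chromophore, whose ultraviolet isomerisation to 2-pyranones is thereby avoided.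

**Step 9**
Reactants: 20 5-hydroxy-3,7-dimethoxy-2-(2,3,4,6-tetramethoxyphenyl)-4H-chromen-4-one
Product: 21 2-(5-hydroxy-3,7-dimethoxy-4-oxo-4H-chromen-2-yl)-3,5-dimethoxycyclohexa-2,5-diene-1,4-dione (target)
Conditions: (NH4)2Ce(NO3)6 (2.2 equiv), MeCN/H2O 2:1, 0 °C
Reagents that add atoms: water O
Why: Oxidative demethylation of a 1,4-dimethoxyarene by tetravalent cerium, in which ring B is by far the most electron-rich arene and C3'/C6' is its only para pair of methoxy groups, so two one-electron oxidations with attack of water at these carbons give the 3',6'-quinone, while ring A is deactivated by the C4 carbonyl group and its C5–OH is held in a hydrogen bond.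

**Compound list**
1 | 1,2,3,5-tetramethoxybenzene | COc1cc(OC)c(OC)c(OC)c1 | starting material
2 | (2,3,4,6-tetramethoxyphenyl)lithium | [Li]c1c(OC)cc(OC)c(OC)c1OC | intermediate
3 | lithium trimethoxy(2,3,4,6-tetramethoxyphenyl)borate | [Li+].CO[B-](OC)(OC)c1c(OC)cc(OC)c(OC)c1OC | intermediate
4 | (2,3,4,6-tetramethoxyphenyl)boronic acid | COc1cc(OC)c(OC)c(OC)c1B(O)O | intermediate
5 | comenic acid (5-hydroxy-4-oxo-4H-pyran-2-carboxylic acid) | OC(=O)c1cc(=O)c(O)co1 | starting material
6 | 6-bromo-5-hydroxy-4-oxo-4H-pyran-2-carboxylic acid | OC(=O)c1cc(=O)c(O)c(Br)o1 | intermediate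
7 | methyl 6-bromo-5-methoxy-4-oxo-4H-pyran-2-carboxylate | COC(=O)c1cc(=O)c(OC)c(Br)o1 | intermediate
8 | methyl 5-methoxy-4-oxo-6-(2,3,4,6-tetramethoxyphenyl)-4H-pyran-2-carboxylate | COC(=O)c1cc(=O)c(OC)c(-c2c(OC)c(OC)c(OC)cc2OC)o1 | intermediate
9 | lithium 5-methoxy-4-oxo-6-(2,3,4,6-tetramethoxyphenyl)-4H-pyran-2-carboxylate | [Li+].[O-]C(=O)c1cc(=O)c(OC)c(-c2c(OC)c(OC)c(OC)cc2OC)o1 | intermediate
10 | 5-methoxy-4-oxo-6-(2,3,4,6-tetramethoxyphenyl)-4H-pyran-2-carboxylic acid | OC(=O)c1cc(=O)c(OC)c(-c2c(OC)c(OC)c(OC)cc2OC)o1 | intermediate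
11 | (2-methylpropoxy)carbonyl 5-methoxy-4-oxo-6-(2,3,4,6-tetramethoxyphenyl)-4H-pyran-2-carboxylate (mixed carbonic anhydride) | CC(C)COC(=O)OC(=O)c1cc(=O)c(OC)c(-c2c(OC)c(OC)c(OC)cc2OC)o1 | intermediate
12 | 2-diazo-1-[5-methoxy-4-oxo-6-(2,3,4,6-tetramethoxyphenyl)-4H-pyran-2-yl]ethanone | [N-]=[N+]=CC(=O)c1cc(=O)c(OC)c(-c2c(OC)c(OC)c(OC)cc2OC)o1 | intermediate
13 | chloroacetaldehyde dimethyl acetal (2-chloro-1,1-dimethoxyethane) | COC(CCl)OC | starting material
14 | sodium methoxyethynide | [Na+].[C-]#COC | intermediate
15 | methoxyethyne | C#COC | intermediate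
16 | 2-[5-methoxy-4-oxo-6-(2,3,4,6-tetramethoxyphenyl)-4H-pyran-2-yl]ethenone | O=C=Cc1cc(=O)c(OC)c(-c2c(OC)c(OC)c(OC)cc2OC)o1 | intermediate
17 | 3-methoxy-4-[5-methoxy-4-oxo-6-(2,3,4,6-tetramethoxyphenyl)-4H-pyran-2-yl]cyclobut-2-en-1-one (racemic) | COC1=CC(=O)C1c1cc(=O)c(OC)c(-c2c(OC)c(OC)c(OC)cc2OC)o1 | intermediate
18 | (3E)-3-methoxy-4-[5-methoxy-4-oxo-6-(2,3,4,6-tetramethoxyphenyl)-4H-pyran-2-yl]buta-1,3-dien-1-one (pyranonyl group cis to the ketene arm) | O=C=C/C(OC)=C\c1cc(=O)c(OC)c(-c2c(OC)c(OC)c(OC)cc2OC)o1 | intermediate
19 | 3,7-dimethoxy-2-(2,3,4,6-tetramethoxyphenyl)-4aH-chromene-4,5-dione (racemic) | COC1=CC(=O)C2C(=O)C(OC)=C(c3c(OC)c(OC)c(OC)cc3OC)OC2=C1 | intermediate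
20 | 5-hydroxy-3,7-dimethoxy-2-(2,3,4,6-tetramethoxyphenyl)-4H-chromen-4-one | COc1cc(O)c2c(=O)c(OC)c(-c3c(OC)c(OC)c(OC)cc3OC)oc2c1 | intermediate
21 | 2-(5-hydroxy-3,7-dimethoxy-4-oxo-4H-chromen-2-yl)-3,5-dimethoxycyclohexa-2,5-diene-1,4-dione (CNP0259413.0) | COC1=CC(=O)C(c2oc3cc(OC)cc(O)c3c(=O)c2OC)=C(OC)C1=O | target

**Step count**
Total steps: 9. Longest linear sequence: 7 steps (5 → 6 → 7 → 8 → 10 → 12 → 20 → 21; steps 2–6, 8 and 9).

**Steps most likely to fail**

Step 8. The ketene may be lost to dimerisation or to reaction with unchanged diazoketone before the ynol ether traps it. The opened cyclobutenone may also fail to close onto the pyranone C=C bond. The fallback uses known chemistry only and builds ring C last, on a preformed ring A; it sets out from aryllithium 2 and returns at 20. Quenching 2 with CO2 and acidifying gives 2,3,4,6-tetramethoxybenzoic acid F1. (COCl)2 with catalytic DMF in CH2Cl2 converts this into 2,3,4,6-tetramethoxybenzoyl chloride F2. A Hoesch reaction of phloroglucinol with methoxyacetonitrile (HCl, ZnCl2, Et2O, 0 °C; then hot water) gives 2-methoxy-1-(2,4,6-trihydroxyphenyl)ethanone F3. Its lithium polyanion (LiN(SiMe3)2, 5 equiv, THF, −78 °C) is C-acylated by F2 in a Baker–Venkataraman-type process to give 2-methoxy-1-(2,3,4,6-tetramethoxyphenyl)-3-(2,4,6-trihydroxyphenyl)propane-1,3-dione F4. Cyclodehydration (H2SO4, AcOH, 95 °C) gives 5,7-dihydroxy-3-methoxy-2-(2,3,4,6-tetramethoxyphenyl)-4H-chromen-4-one F5. One equivalent of MeI with K2CO3 in acetone then methylates only the unchelated C7 hydroxyl and delivers 20.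

Step 4. Protodeboronation of the electron-rich, di-ortho-substituted boronic acid may outrun the slow transmetalation to the hindered palladium centre. The fallback replaces boron by zinc in a base-free and water-free Negishi coupling; it sets out from aryllithium 2 (with bromide 7 as partner) and returns at 8. Adding ZnCl2 in THF to 2 at 0 °C gives chloro(2,3,4,6-tetramethoxyphenyl)zinc F6. This is coupled in the same flask with 7 (Pd2(dba)3, RuPhos, THF, 60 °C), and the methyl ester tolerates the arylzinc reagent.

Step 9. One-electron oxidation of the phenolic ring A may compete with that of ring B and lead to oxidative coupling or degradation. The fallback masks the phenol as an electron-poor ester before the oxidation; it sets out from 20 and returns at 21. Ac2O, pyridine and catalytic DMAP give 3,7-dimethoxy-4-oxo-2-(2,3,4,6-tetramethoxyphenyl)-4H-chromen-5-yl acetate F7. (NH4)2Ce(NO3)6 in MeCN/H2O at 0 °C then oxidises ring B alone to 2-(2,4-dimethoxy-3,6-dioxocyclohexa-1,4-dien-1-yl)-3,7-dimethoxy-4-oxo-4H-chromen-5-yl acetate F8. Catalytic HCl in MeOH at rt removes the labile peri acetate by transesterification. Under these conditions any exchange of the quinone methoxy groups with methanol is degenerate.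

**Further compounds**
F1 | step 8 | 2,3,4,6-tetramethoxybenzoic acid | COc1cc(OC)c(OC)c(OC)c1C(=O)O
F2 | step 8 | 2,3,4,6-tetramethoxybenzoyl chloride | COc1cc(OC)c(OC)c(OC)c1C(=O)Cl
F3 | step 8 | 2-methoxy-1-(2,4,6-trihydroxyphenyl)ethanone | COCC(=O)c1c(O)cc(O)cc1O
F4 | step 8 | 2-methoxy-1-(2,3,4,6-tetramethoxyphenyl)-3-(2,4,6-trihydroxyphenyl)propane-1,3-dione (racemic, enolisable) | COC(C(=O)c1c(O)cc(O)cc1O)C(=O)c1c(OC)c(OC)c(OC)cc1OC
F5 | step 8 | 5,7-dihydroxy-3-methoxy-2-(2,3,4,6-tetramethoxyphenyl)-4H-chromen-4-one | COc1cc(OC)c(-c2oc3cc(O)cc(O)c3c(=O)c2OC)c(OC)c1OC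
F6 | step 4 | chloro(2,3,4,6-tetramethoxyphenyl)zinc | Cl[Zn]c1c(OC)cc(OC)c(OC)c1OC
F7 | step 9 | 3,7-dimethoxy-4-oxo-2-(2,3,4,6-tetramethoxyphenyl)-4H-chromen-5-yl acetate | CC(=O)Oc1cc(OC)cc2oc(-c3c(OC)c(OC)c(OC)cc3OC)c(OC)c(=O)c12
F8 | step 9 | 2-(2,4-dimethoxy-3,6-dioxocyclohexa-1,4-dien-1-yl)-3,7-dimethoxy-4-oxo-4H-chromen-5-yl acetate | CC(=O)Oc1cc(OC)cc2oc(C3=C(OC)C(=O)C(OC)=CC3=O)c(OC)c(=O)c12
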